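Put the next charge into winter's continuous tank, and not into summer's closed flask or spring's tube.

| flask | substrate | enzyme | remark | time |
|---|---|---|---|---|
| birch | 5 mM | 0.50 µM | run made earlier |  |
| alder | 5 mM | 0.70 µM | run made earlier |  |
| maple | 5 mM | 1.1 µM | run made earlier |  |
| noon | 5.0 mM | 0.50 µM | a single well-mixed tank run continuously and read at steady state, 2.0 min in it on average |  |
| winter | 5.0 mM | 0.50 µM | a single well-mixed tank run continuously and read at steady state, 10.0 min in it on average |  |
| summer | 5.0 mM | 0.50 µM | a closed flask charged with all of it at once and left for 2.0 min | 2.0 min |
| spring | 5.0 mM | 0.50 µM | plug flow through a tube for 2.0 min, no back-mixing | 2.0 min |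

- birch (time / s: target / %, uncatalysed product / %): 10.0: 24, 42; 12.0: 28, 45; 20.0: 39, 52; 30.0: 40, 50; 40.0: 40, 52; 60.0: 41, 50; 80.0: 44, 50
- alder (time / s: target / %, uncatalysed product / %): 10.0: 30, 38; 20.0: 47, 44; 30.0: 51, 43; 40.0: 45, 47; 50.0: 46, 46; 60.0: 46, 47; 80.0: 50, 46
- maple (time / s: target / %, uncatalysed product / %): 10.0: 48, 33; 12.0: 55, 31; 20.0: 58, 36; 30.0: 58, 36; 40.0: 61, 34; 60.0: 61, 37; 80.0: 60, 35

(scatter of a reading: 1.5 percentage points)

- the stated concentrations are those of everything mixed, before any reaction; amounts are the same in each set-up
- on the list of suspects stand: substrate <-> dormant form; substrate + enzyme -> target + enzyme; substrate -> uncatalysed product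
- the earlier runs were made in a closed, stirred flask

* the set-up with the highest share of target in all that became target or uncatalysed product, at the outlet or at the end ("none" if the first two lie within 2 percentage points) (noon / winter / summer / spring / none)
* share of target in all that became target or uncatalysed product, at the outlet or at the end, noon
* share of target in all that became target or uncatalysed product, at the outlet or at the end, winter
* share of target in all that became target or uncatalysed product, at the outlet or at the end, summer
* share of target in all that became target or uncatalysed product, at the outlet or at the end, spring

Read the birch run first, since it has the charge of these set-ups. Between 10.0 s and 20.0 s the birch readings gain 15 percentage points of target and 10 points of uncatalysed product, so its local share reads 60.0%. The local share is the part of what forms over a stretch that is target, in the usual term the differential selectivity. Up to 10.0 s the birch share reads 36.4%, so the birch reading is higher in the later stretch, where [substrate] is lower. Each reading carries 1.5 points of scatter.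

Now freeze [substrate]. Summer and spring pass through the rich start, and birch reads 46.8% at 80.0 s. A well-mixed tank at steady state holds one [substrate], so its outlet share is the local share at that value. My own reckoning takes both tanks to hold [substrate] below that of the birch stretch, so it puts them above 60.0%, and winter, with its mean stay of 10.0 min, at the lower [substrate].

The forecast gives 68% for noon, 71% for winter, 46% for summer and 46% for spring, and concludes: “Winter is best, though narrowly”.

    substrate ⇌ dormant form (K = 2.10, k = 0.0120 s⁻¹)
    substrate + enzyme → target + enzyme, rate k2*[substrate]*[enzyme]/(1 + ([substrate]/Km2)) (1.10 mM, k = 3.00 × 10⁵ L mol⁻¹ s⁻¹)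
    substrate → uncatalysed product (k = 0.0660 s⁻¹)

Winter leads at 68.7%, with noon at 65.8%, summer at 44.7% and spring at 44.7%, and the forecast stands within its tolerance. The return of dormant form to substrate makes no difference to winter's share. Against the birch reading of the local share, 60.0%, summer lies 15 points below. Noon lies 5.8 points above, with 4.00% of the charged substrate at its outlet. Winter, with [substrate] at 0.0387 mM, lies 8.7 points above.

The numbers in the tables were generated by integration on assumed constants, and the scatter is random.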